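Look for the ceiling on L first.

| setting | maple | ash | birch | south-west | north | south | east | west |
|---|---|---|---|---|---|---|---|---|
| Z | 0.020 M | 0.020 M | 0.013 M | 0.020 M | 0.020 M | 0.0060 M | 0.0060 M | 0.020 M |
| Q | 1.2 equiv | 5.3 equiv | 1.5 equiv | 1.50 equiv | 1.50 equiv | 1.50 equiv | 1.50 equiv | 6.00 equiv |
| X | 5 mol% | 5 mol% | 5 mol% | 20 mol% | 5 mol% | 5 mol% | 1.5 mol% | 5 mol% |
| temperature | −45 °C | −20 °C | −45 °C | 0 °C | 0 °C | 0 °C | 0 °C | −40 °C |
| remark | run made earlier | run made earlier | run made earlier |  |  |  |  |  |
| time |  |  |  | 5.0 min | 5.0 min | 5.0 min | 5.0 min | 5.0 min |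

| run | time / min | L / % |
|---|---|---|
| maple | 4.00 | 0.4 |
| maple | 6.00 | 0 |
| maple | 10.0 | 0.9 |
| maple | 12.0 | 1.3 |
| maple | 20.0 | 3.9 |
| maple | 30.0 | 5.4 |
| maple | 50.0 | 7.8 |
| ash | 1.00 | 3.9 |
| ash | 2.00 | 8.4 |
| ash | 2.50 | 10.1 |
| ash | 4.00 | 14.8 |
| ash | 5.00 | 17.0 |
| ash | 8.00 | 22.4 |
| ash | 15.0 | 29.6 |
| birch | 4.00 | 0 |
| birch | 8.00 | 0 |
| birch | 12.0 | 0.7 |
| birch | 25.0 | 3.8 |
| birch | 50.0 | 7.1 |

(readings scatter by 0.5 percentage points)

- the earlier runs were read with a standard deviation of 0.5 percentage points

* the flasks by amount of L, in percent of the Z charged, highest first, at 5.0 min (south-west / north / south / east / west)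
* the same order at 40 min (south-west / north / south / east / west)
* the amount of L, in percent of the Z charged of the flask you put first, at 5.0 min
* the amount of L, in percent of the Z charged of the flask you put last, at 5.0 min

The ash run bends: its slope falls from 0.0420 min⁻¹ near L = 4.20% to 0.0103 min⁻¹ near L = 26.0%, fractions of the Z charged.

My own reckoning supposes that L is lost in a step that, like its making, runs with Z. Z then cancels from the ratio of the two rates, and L heads for a level a at which it is lost as fast as it is made, a level proportional to the X charged. Carrying the slope on as a straight line to zero gives, for ash: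

a = 33.1%

This is the balance level, a kind of selectivity, at 5 mol% of X.

Two extreme flasks can be solved at once. With a far above the charge, no L is lost and L ends at the whole charge. With a far below it, L stops at a and the remaining Z is wasted. South-west lies between them, with 20 mol% of X against 5 mol% in ash; my reckoning scales a with the X charged and leaves the temperature and Q out of it:

a = 132%

That stands above the charge, but not far above it. Ash's early slope, scaled to this X but with ash's 5.3 equiv of Q in place of the 1.50 equiv of south-west, gives an estimate of 5.95 min to empty Z at −20 °C; south-west is warmer, so my reckoning takes Z as used up by 5.0 min. Integrating over the whole charge gives: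

L = a(1 − exp(−(1 + L)/(2a)))

Starting from 0.5, this gives 57.2%, then 59.3%, my figure for south-west.

The forecast differs. It gives south-west > west > north > south > east at 5.0 min and west > south-west > north > south > east at 40 min, with top 10% (7% to 15%) and low 1.2% (0.5% to 2.5%). Its ground: “L curves over long before Z or Q run out, which suggests the catalyst is dying”.

The flasks give south-west > north > south > east > west at 5.0 min, with top 62.3% and low 1.41%, and south-west > south > north > west > east at 40 min.

    D → E (k = 0.800 s⁻¹, Ea = 64.0 kJ mol⁻¹)
    Z + L → G (k = 1.00 M⁻¹ s⁻¹, Ea = 50.0 kJ mol⁻¹)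
    J → X + L (k = 0.730 s⁻¹, Ea = 57.0 kJ mol⁻¹)
    Z + E → J (k = 11.0 M⁻¹ s⁻¹, Ea = 50.0 kJ mol⁻¹)
    Q + X ⇌ D (K = 42.0 M⁻¹, k = 19.0 M⁻¹ s⁻¹, Ea = 43.0 kJ mol⁻¹, ΔH = −7.00 kJ mol⁻¹)
    (constants at 0 °C)

South-west stops at 62.3%, with 37.7% of the charge in G and Z at 0%, because of the loss of Z + L to G: the same run without that step gives >99.9%. The balance level 132% describes that competition, and it is scaled from ash by the X charged, with no temperature in the reckoning. A flask like south-west kept at −15 °C has the same X, so the reckoned level stays 132%, and that flask holds 58.1% of L at 5.0 min, with Z still at 6.10%.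

Readings and results were generated by integration for substances that don't exist; noise was put on by code.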